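## The problem

Thymol numbering is used: C1–C6 are the ring, C7 is the benzylic CH2 on C1, the phenol oxygen sits on C3, and C4 carries C8 with its two one-carbon arms C9 and C10.

- Target 12 is a 1,2,4-trisubstituted benzene. C4 bears a fully substituted oxirane carbon C8, C3 bears an aryl isobutyrate and C7 an alkyl isobutyrate. C8 also holds the oxirane CH2 (C9) and an acetoxymethyl arm (C10).
- The skeleton needs only one C–C bond (C4–C8). The difficulty is C8, the only stereocentre: it is quaternary, benzylic and oxygen-bound, and no neighbouring stereocentre can relay its (S) configuration, so a reagent or catalyst must set it.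
- C8 is stereogenic only because its two CH2O arms differ (ring ether at C9, acetate at C10). Any acetyl shift between O9 and O10 in an open-chain precursor is therefore racemization.
- The aryl isobutyrate is an activated ester placed where a six-membered acyl transfer to an oxygen on C8 is possible. Alkoxides at C8 must be avoided once it is in place.
- The 2-aryl-2-alkyloxirane is acid-labile (tertiary benzylic C–O) and would be opened intramolecularly by a free ortho phenoxide. The phenol must be acylated before the oxirane exists, and the oxirane should be made last under neutral conditions.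
- The enabling feature is the latent symmetry at C8. Joining O9 to C10 turns C8, its oxygen and its two arms into an achiral 3-aryloxetan-3-ol with ring C8–C9–O–C10 and two enantiotopic C–O bonds. The nucleophile needed to break one of them is acetate, the group the target carries on C10.

## Retrosynthesis

**12 ⇒ 11.** The oxirane O–C9 bond is cut, keeping the C8–O bond, which gives the (S)-diol monoacetate 11. Cutting C8–O instead would ask for substitution at a tertiary benzylic carbon, and cutting C8–C9 leads to a methylene-transfer route (Alternative 1). Precursor 11 is acyclic and differs from 12 by one molecule of water. The forward step must activate only the primary C9 hydroxyl, leave C8 untouched and stay non-basic so that no ester migrates; a Mitsunobu cyclodehydration meets this.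

**11 ⇒ 9 + 10.** The C10–O(acetate) bond is cut and C10 is reconnected to O9, giving the achiral oxetanol 9 and acetic acid 10.
- Against the neighbouring cut at the acetyl–O bond (acylation of a triol, Alternative 3), this cut delivers the acetate as the nucleophile, wastes no atom and works on a substrate that already carries both isobutyrates.
- Precursor 9 has no stereocentre. The forward reaction must tell two enantiotopic CH2 groups apart, open by SN2 without ionization at C8 and be over before the acetyl group of 11 moves.
- Three measures support the step from within:
  - Acetic acid 10 is used in toluene, where it pairs with a chiral phosphoric acid, which raises both the acidity of the catalyst and the nucleophilicity of the carboxylic acid.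
  - The tertiary hydroxyl of 9 is left free as an extra hydrogen-bond contact.
  - Both isobutyrates are installed beforehand, so the aryl group is a poor cation stabilizer and only one neutral step follows.

**9 ⇒ 7 + 8.** Two acyl–O bonds are cut, giving triol 7 and isobutyryl chloride 8. The two esters are the same acyl group, so one operation installs both. The tertiary hydroxyl is distinguished by steric hindrance alone. The forward step needs chemoselectivity for phenol and primary alcohol and conditions too weakly basic to form a C8 alkoxide.

**7 ⇒ 6.** Two Si–O bonds are cut. The silyl ethers of 6 exist only to carry the phenol and the benzylic alcohol through an organolithium step. Fluoride removes both in one operation and is not expected to attack the oxetane or the tertiary alcohol.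

**6 ⇒ 3 + 4, through 5.** The C4–C8 bond is cut into aryllithium 5 (from bromide 3) and oxetan-3-one 4. Ketone 4 supplies C8, C9, C10 and their ring oxygen in one piece, already cyclic and symmetric; building the oxetane by cyclizing an open triol would be longer. The forward step asks for bromine–lithium exchange next to a silyloxy group without 1,3 silyl migration, which is why both silyl groups are triisopropylsilyl, and for addition to the ketone faster than enolization.

**3 ⇒ 2 ⇒ 1.** Silylation and ester reduction lead back to commercial ester 1, whose Br, OH and CO2Me already sit at C4, C3 and C1 of the target.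

## Roads not taken

**Alternative 1:** asymmetric methylene transfer to a ketone.
- Cut: C8–C9 and O–C9 of the oxirane, leading to the α-alkoxy aryl ketone A1.
- Forward key step: a sulfoxonium methylide adds to A1 under a chiral lanthanum–lithium binaphthoxide catalyst, giving oxirane A2 with ring and stereocentre formed together.
- Merits: the reaction class is known for aryl ketones, both catalyst antipodes are available, and the stereocentre is set in a C–C bond-forming step. Its precedent is closer than that of the chosen key step.
- Weak points: the precedent for high selectivity rests on methyl ketones, whereas A1 has a CH2O(4-methoxybenzyl) group in place of methyl and an ortho silyloxy substituent that twists the aryl ketone. After the key step the oxirane must survive two desilylations, two isobutyrylations, oxidative ether cleavage and acetylation. Fluoride would set a phenoxide free next to the oxirane, the 5-exo opening the target cannot tolerate.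
- Comparison: the chosen plan sets against the better precedent the fact that its oxirane is made last with every ester in place.

**Alternative 2:** phenoxide-directed ortho Friedel–Crafts reaction.
- Cut: the C4–C8 bond, leading to phenol A3 and alkoxypyruvate A4.
- Forward key step: the chiral titanium binaphthoxide phenoxide of A3 attacks the ketone carbon of A4 through its ortho carbon, giving the tertiary α-hydroxy ester A5.
- Merits: it is convergent, forms the aryl–C8 bond and the stereocentre at once, needs no phenol protection and already has the benzylic isobutyrate in place. In convergence it is better than the chosen linear route.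
- Weak points: the titanium reagent is likely stoichiometric, and attack para to the phenol oxygen competes. In A5, C9 is at the ester oxidation level, so the ethyl ester must be reduced in the presence of the benzylic isobutyrate. The free ortho phenol of A5 can also lactonize onto that ester. About five further steps follow (reduction, phenol acylation, oxirane closure, ether cleavage, acetylation), two of them on the finished oxirane.
- Comparison: the chosen plan offers correct oxidation levels from the start and a single step after the stereocentre is set.

**Alternative 3:** lipase desymmetrization of a prochiral triol.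
- Cut: the acetyl–O10 bond, leading to triol A6.
- Forward key step: a lipase transfers acetyl from an enol acetate to one enantiotopic primary hydroxyl, giving monoacetate A7.
- Merits: enzymatic desymmetrization of 2-substituted propane-1,3-diols is established, mild and cheap, and the nucleophilicity question of the chosen plan does not arise. In precedent it is clearly the stronger route.
- Weak points: the enzyme must accept a tertiary carbinol flanked by a bulky ortho-silyloxy aryl group. The sense of selection is fixed by the enzyme and cannot be reversed by taking a mirror-image catalyst. A7 still carries two silyl ethers, so after oxirane closure they must be exchanged for isobutyrates next to the oxirane and the migration-prone acetate.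
- Comparison: 11 is the isobutyrate analogue of A7, reached with the final ester pattern, so one step remains where Alternative 3 needs about four. The chosen plan accepts an untested key step for that gain.

Key step: step 6

Assumption: the sense of enantiotopic-group selection by a given catalyst antipode cannot be derived from structure alone; the one that opens the pro-S methylene of 9 is assigned by a test reaction.

## Route

Step 1
Reactants: 1 methyl 4-bromo-3-hydroxybenzoate
Product: 2 2-bromo-5-(hydroxymethyl)phenol
Conditions: LiAlH4, THF, 0 °C → rt; then 1 M aq. HCl, 0 °C
Reagents that add atoms: none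
Why: Hydride reduction of the methyl ester to the primary alcohol, the phenol being carried as its aluminate; an aryl bromide is not expected to be reduced at this temperature.

Step 2
Reactants: 2 2-bromo-5-(hydroxymethyl)phenol
Product: 3 1-bromo-2-[(triisopropylsilyl)oxy]-4-{[(triisopropylsilyl)oxy]methyl}benzene
Conditions: i-Pr3SiCl (2.4 equiv), imidazole, DMF, rt → 40 °C
Reagents that add atoms: triisopropylsilyl chloride, CC(C)[Si](Cl)(C(C)C)C(C)C
Why: Standard imidazole-promoted silylation of a phenol and a primary alcohol; the bulky silyl group is chosen to slow silyl migration in the next step.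

Step 3
Reactants: 3 1-bromo-2-[(triisopropylsilyl)oxy]-4-{[(triisopropylsilyl)oxy]methyl}benzene; 4 oxetan-3-one
Product: 6 3-{2-[(triisopropylsilyl)oxy]-4-{[(triisopropylsilyl)oxy]methyl}phenyl}oxetan-3-ol, via aryllithium 5 (not isolated)
Conditions: n-BuLi (1.05 equiv), THF, −78 °C, 15 min; then 4, −78 °C; then H2O
Reagents that add atoms: none
Why: Bromine–lithium exchange followed by 1,2-addition of the aryllithium to a ketone; the exchange is fast at −78 °C, where 1,3 oxygen-to-carbon silyl shift of a triisopropylsilyl group should be slow, and the strained ketone 4 is a good electrophile that enolizes poorly.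

Step 4
Reactants: 6 3-{2-[(triisopropylsilyl)oxy]-4-{[(triisopropylsilyl)oxy]methyl}phenyl}oxetan-3-ol
Product: 7 3-[2-hydroxy-4-(hydroxymethyl)phenyl]oxetan-3-ol
Conditions: n-Bu4NF (2.5 equiv), THF, 0 °C → rt; then H2O
Reagents that add atoms: none
Why: Fluoride-induced cleavage of both Si–O bonds (aryl silyl ether first, primary alkyl silyl ether more slowly); an unactivated 3,3-disubstituted oxetane and a tertiary alcohol should be inert to fluoride and to the transient phenoxide at this temperature.

Step 5
Reactants: 7 3-[2-hydroxy-4-(hydroxymethyl)phenyl]oxetan-3-ol; 8 isobutyryl chloride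
Product: 9 2-(3-hydroxyoxetan-3-yl)-5-{[(2-methylpropanoyl)oxy]methyl}phenyl 2-methylpropanoate
Conditions: 8 (2.1 equiv), pyridine, CH2Cl2, −10 → 0 °C
Reagents that add atoms: none
Why: Acylation of the phenol and the primary alcohol through the N-acylpyridinium ion; without a nucleophilic catalyst such as 4-(dimethylamino)pyridine the hindered tertiary hydroxyl should stay free, and pyridine is too weak a base to form the C8 alkoxide that an aryl-to-alkyl acyl shift would need.

Step 6
Reactants: 9 2-(3-hydroxyoxetan-3-yl)-5-{[(2-methylpropanoyl)oxy]methyl}phenyl 2-methylpropanoate; 10 acetic acid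
Product: 11 (2S)-2,3-dihydroxy-2-{2-[(2-methylpropanoyl)oxy]-4-{[(2-methylpropanoyl)oxy]methyl}phenyl}propyl acetate
Conditions: TRIP [3,3′-bis(2,4,6-triisopropylphenyl)-1,1′-binaphthalene-2,2′-diyl hydrogen phosphate] (10 mol %, enantiomer chosen for the configuration of 11), 10 (3 equiv), toluene, 25 °C (to 40 °C if slow); cold aq. NaHCO3 wash; product used at once
Reagents that add atoms: none
Why: Proposed new method: in toluene the phosphoric acid and acetic acid should form a doubly hydrogen-bonded pair in which the P–OH proton is more acidic and the carboxylic acid more nucleophilic; the P–OH activates the oxetane oxygen of 9 while the bound acetic acid attacks one CH2 from the rear in an SN2 opening driven by about 25 kcal/mol of ring strain, forming the C10–O(acetate) bond and freeing O9 as a hydroxyl. The closest known reaction types are the chiral phosphoric acid-catalysed opening of meso-epoxides by carboxylic acids and the chiral phosphoric acid-catalysed desymmetrization of 3-substituted oxetanes by thiols, halide and tethered heteroatom nucleophiles; a carboxylic acid as intermolecular nucleophile for an oxetane has not been shown. No ring closes; the oxetane opens. C8 is not a reaction site: its configuration follows only from which enantiotopic CH2 is attacked, a choice made by the chiral pocket of the catalyst (catalyst control, since 9 is achiral), and the pro-S methylene must react to give (S)-11. The step needs enantiotopic-group selectivity, SN2 opening in preference to ionization at C8, and no acyl shift afterwards; the free tertiary hydroxyl gives a second hydrogen bond to the phosphoryl oxygen that fixes 9 in the pocket, the ortho-acyloxy aryl group and the strained ring disfavour a C8 cation, and both isobutyrates are inert to a weak acid in toluene. Acetic acid alone should not open a 3,3-disubstituted oxetane at this temperature, so no racemic background is expected.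

Step 7
Reactants: 11 (2S)-2,3-dihydroxy-2-{2-[(2-methylpropanoyl)oxy]-4-{[(2-methylpropanoyl)oxy]methyl}phenyl}propyl acetate
Product: 12 [(2S)-2-{2-[(2-methylpropanoyl)oxy]-4-{[(2-methylpropanoyl)oxy]methyl}phenyl}oxiran-2-yl]methyl acetate
Conditions: PPh3 (1.3 equiv), diisopropyl azodicarboxylate (1.3 equiv), toluene, 0 °C → rt
Reagents that add atoms: none
Why: Mitsunobu cyclodehydration of a 1,2-diol: the primary C9 hydroxyl is activated on phosphorus and displaced by the tertiary C8 oxygen (3-exo-tet), so no bond to C8 is made or broken and the (S) configuration from step 6 is carried over; the medium is near neutral, so the acetate and the aryl isobutyrate should not migrate, and acetic acid must be absent because it would be esterified onto O9.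

## Compound list

1 | methyl 4-bromo-3-hydroxybenzoate | COC(=O)c1ccc(Br)c(O)c1 | starting material
2 | 2-bromo-5-(hydroxymethyl)phenol | OCc1ccc(Br)c(O)c1 | intermediate
3 | 1-bromo-2-[(triisopropylsilyl)oxy]-4-{[(triisopropylsilyl)oxy]methyl}benzene | CC(C)[Si](OCc1ccc(Br)c(O[Si](C(C)C)(C(C)C)C(C)C)c1)(C(C)C)C(C)C | intermediate
4 | oxetan-3-one | O=C1COC1 | starting material
5 | {2-[(triisopropylsilyl)oxy]-4-{[(triisopropylsilyl)oxy]methyl}phenyl}lithium | [Li]c1ccc(CO[Si](C(C)C)(C(C)C)C(C)C)cc1O[Si](C(C)C)(C(C)C)C(C)C | intermediate
6 | 3-{2-[(triisopropylsilyl)oxy]-4-{[(triisopropylsilyl)oxy]methyl}phenyl}oxetan-3-ol | OC1(c2ccc(CO[Si](C(C)C)(C(C)C)C(C)C)cc2O[Si](C(C)C)(C(C)C)C(C)C)COC1 | intermediate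
7 | 3-[2-hydroxy-4-(hydroxymethyl)phenyl]oxetan-3-ol | OCc1ccc(C2(O)COC2)c(O)c1 | intermediate
8 | isobutyryl chloride (2-methylpropanoyl chloride) | CC(C)C(=O)Cl | starting material
9 | 2-(3-hydroxyoxetan-3-yl)-5-{[(2-methylpropanoyl)oxy]methyl}phenyl 2-methylpropanoate | OC1(c2ccc(COC(=O)C(C)C)cc2OC(=O)C(C)C)COC1 | intermediate
10 | acetic acid | CC(=O)O | starting material
11 | (2S)-2,3-dihydroxy-2-{2-[(2-methylpropanoyl)oxy]-4-{[(2-methylpropanoyl)oxy]methyl}phenyl}propyl acetate | CC(=O)OC[C@](O)(c1ccc(COC(=O)C(C)C)cc1OC(=O)C(C)C)CO | intermediate
12 | [(2S)-2-{2-[(2-methylpropanoyl)oxy]-4-{[(2-methylpropanoyl)oxy]methyl}phenyl}oxiran-2-yl]methyl acetate (CNP0151517.1) | CC(=O)OC[C@]1(c2ccc(COC(=O)C(C)C)cc2OC(=O)C(C)C)CO1 | target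

## Step count and risks

Total: 7 steps. Longest linear sequence: 7 steps (1 → 12).

**Step 6 (key step, proposed new method).**
- What may go wrong:
  - Attack of the weakly nucleophilic carboxylic acid on a neopentyl-type oxetane CH2 may be too slow at temperatures where the catalyst still discriminates, so that heating erodes enantiotopic-group selectivity.
  - Prolonged contact with acid may allow a 1,3-acetyl shift between O10 and O9, which is racemization, or a 1,2-shift to the C8 oxygen.
  - A more acidic catalyst could bring ionization at C8 into play.
- Fallback (known chemistry): it sets out from 9 and returns to the route at 12.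
  - Oxetane 9 is opened by chloride, the established nucleophile for chiral phosphoric acid-catalysed desymmetrization of 3-substituted oxetanes. Hydrogen chloride is released slowly from Me3SiCl and moist molecular sieves, and the catalyst antipode that opens the pro-R methylene is used. This should give the chlorohydrin diol F1, 2-[(2R)-1-chloro-2,3-dihydroxypropan-2-yl]-5-{[(2-methylpropanoyl)oxy]methyl}phenyl 2-methylpropanoate.
  - Its only primary hydroxyl is acetylated (acetyl chloride, 2,4,6-collidine, CH2Cl2, −40 °C) to the chloro acetate F2, (2R)-3-chloro-2-hydroxy-2-{2-[(2-methylpropanoyl)oxy]-4-{[(2-methylpropanoyl)oxy]methyl}phenyl}propyl acetate.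
  - Powdered K2CO3 in MeCN at 0 °C then closes the tertiary hydroxyl onto CH2Cl to give 12, bypassing 11 and step 7.
  - The roles of the two arms are exchanged relative to the main route, which is why the other methylene must be opened. The basic closure carries a risk of acyl shift that the main route avoids.

**Step 7.**
- What may go wrong:
  - If phosphorus ends up on the tertiary oxygen, ionization at C8 would cost configuration.
  - The basic hydrazide anion may promote acetyl migration before closure.
  - The cyclic phosphorane formed from the diol may collapse sluggishly.
- Fallback: it sets out from 11 and returns at 12.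
  - Selective sulfonylation of the primary hydroxyl (methanesulfonyl chloride, 2,4,6-collidine, CH2Cl2, −20 °C) gives the mesylate F3, (2R)-2-hydroxy-3-[(methylsulfonyl)oxy]-2-{2-[(2-methylpropanoyl)oxy]-4-{[(2-methylpropanoyl)oxy]methyl}phenyl}propyl acetate.
  - Intramolecular displacement with powdered K2CO3 in MeCN at 0 °C gives 12.

**Step 3.**
- What may go wrong:
  - A 1,3 oxygen-to-carbon silyl shift in aryllithium 5 before it meets the ketone.
  - Proton transfer from oxetan-3-one in place of addition.
- Fallback: it sets out from 2 and returns at 7, with benzyl ethers that cannot migrate.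
  - Double benzylation (benzyl bromide, NaH, DMF, 0 °C → rt) gives the dibenzyl ether F4, 2-(benzyloxy)-4-[(benzyloxy)methyl]-1-bromobenzene.
  - Bromine–lithium exchange (n-BuLi, THF, −78 °C) gives the aryllithium F5, {2-(benzyloxy)-4-[(benzyloxy)methyl]phenyl}lithium.
  - Addition to 4 gives the oxetanol F6, 3-{2-(benzyloxy)-4-[(benzyloxy)methyl]phenyl}oxetan-3-ol.
  - Hydrogenolysis (H2, Pd/C, ethyl acetate, rt) removes both benzyl groups and gives 7.

**Step 5.**
- What may go wrong:
  - Over-acylation at the tertiary hydroxyl.
  - Transfer of the aryl isobutyrate to the C8 oxygen during work-up.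
- Fallback: it sets out from 7 and returns at 9, with two reagent-controlled single acylations.
  - Candida antarctica lipase B with vinyl 2-methylpropanoate in tert-butyl methyl ether at 30 °C should acylate only the primary alcohol, giving the monoester F7, [3-hydroxy-4-(3-hydroxyoxetan-3-yl)phenyl]methyl 2-methylpropanoate.
  - The phenol is then acylated as its phenoxide (isobutyric anhydride, K2CO3, acetone, 0 °C) to give 9.

Further compounds
F1 | step 6 | 2-[(2R)-1-chloro-2,3-dihydroxypropan-2-yl]-5-{[(2-methylpropanoyl)oxy]methyl}phenyl 2-methylpropanoate | OC[C@](O)(c1ccc(COC(=O)C(C)C)cc1OC(=O)C(C)C)CCl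
F2 | step 6 | (2R)-3-chloro-2-hydroxy-2-{2-[(2-methylpropanoyl)oxy]-4-{[(2-methylpropanoyl)oxy]methyl}phenyl}propyl acetate | CC(=O)OC[C@](O)(c1ccc(COC(=O)C(C)C)cc1OC(=O)C(C)C)CCl
F3 | step 7 | (2R)-2-hydroxy-3-[(methylsulfonyl)oxy]-2-{2-[(2-methylpropanoyl)oxy]-4-{[(2-methylpropanoyl)oxy]methyl}phenyl}propyl acetate | CC(=O)OC[C@](O)(c1ccc(COC(=O)C(C)C)cc1OC(=O)C(C)C)COS(C)(=O)=O
F4 | step 3 | 2-(benzyloxy)-4-[(benzyloxy)methyl]-1-bromobenzene | Brc1ccc(COCc2ccccc2)cc1OCc1ccccc1
F5 | step 3 | {2-(benzyloxy)-4-[(benzyloxy)methyl]phenyl}lithium | [Li]c1ccc(COCc2ccccc2)cc1OCc1ccccc1
F6 | step 3 | 3-{2-(benzyloxy)-4-[(benzyloxy)methyl]phenyl}oxetan-3-ol | OC1(c2ccc(COCc3ccccc3)cc2OCc2ccccc2)COC1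
F7 | step 5 | [3-hydroxy-4-(3-hydroxyoxetan-3-yl)phenyl]methyl 2-methylpropanoate | CC(C)C(=O)OCc1ccc(C2(O)COC2)c(O)c1
A1 | alternative 1 | 2-[(4-methoxybenzyl)oxy]-1-{2-[(triisopropylsilyl)oxy]-4-{[(triisopropylsilyl)oxy]methyl}phenyl}ethan-1-one | COc1ccc(COCC(=O)c2ccc(CO[Si](C(C)C)(C(C)C)C(C)C)cc2O[Si](C(C)C)(C(C)C)C(C)C)cc1
A2 | alternative 1 | (2S)-2-{[(4-methoxybenzyl)oxy]methyl}-2-{2-[(triisopropylsilyl)oxy]-4-{[(triisopropylsilyl)oxy]methyl}phenyl}oxirane | COc1ccc(COC[C@]2(c3ccc(CO[Si](C(C)C)(C(C)C)C(C)C)cc3O[Si](C(C)C)(C(C)C)C(C)C)CO2)cc1
A3 | alternative 2 | 3-hydroxybenzyl 2-methylpropanoate | CC(C)C(=O)OCc1cccc(O)c1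
A4 | alternative 2 | ethyl 3-[(4-methoxybenzyl)oxy]-2-oxopropanoate | CCOC(=O)C(=O)COCc1ccc(OC)cc1
A5 | alternative 2 | ethyl (2R)-2-hydroxy-2-{2-hydroxy-4-{[(2-methylpropanoyl)oxy]methyl}phenyl}-3-[(4-methoxybenzyl)oxy]propanoate | COc1ccc(COC[C@](O)(c2ccc(COC(=O)C(C)C)cc2O)C(=O)OCC)cc1
A6 | alternative 3 | 2-{2-[(triisopropylsilyl)oxy]-4-{[(triisopropylsilyl)oxy]methyl}phenyl}propane-1,2,3-triol | OCC(O)(CO)c1ccc(CO[Si](C(C)C)(C(C)C)C(C)C)cc1O[Si](C(C)C)(C(C)C)C(C)C
A7 | alternative 3 | (2S)-2,3-dihydroxy-2-{2-[(triisopropylsilyl)oxy]-4-{[(triisopropylsilyl)oxy]methyl}phenyl}propyl acetate | CC(=O)OC[C@](O)(c1ccc(CO[Si](C(C)C)(C(C)C)C(C)C)cc1O[Si](C(C)C)(C(C)C)C(C)C)CO
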